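If Tuesday's target peak stays small while Sunday's keeps climbing, the catalyst charged is worth counting against the impurity charged.

| flask | starting material | second substrate | reagent | free catalyst | impurity | temperature | remark | time |
|---|---|---|---|---|---|---|---|---|
| Tuesday's | 0.22 M | 0.50 equiv | 3 equiv | 0.39 mol% | 0.92 mM | 10 °C | run made earlier |  |
| Monday's | 0.63 M | 0.50 equiv | 3 equiv | 0.39 mol% | 0.92 mM | 21 °C | run made earlier |  |
| Sunday's | 0.40 M | 0.50 equiv | 3 equiv | 0.91 mol% | 0.92 mM | 10 °C | run made earlier |  |
| alpha | 0.20 M | 0.500 equiv | 3.00 equiv | 1.5 mol% | 0.25 mM | 25 °C |  | 8.0 h |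
| zeta | 0.40 M | 0.500 equiv | 3.00 equiv | 0.39 mol% | 0.92 mM | 25 °C |  | 8.0 h |
| delta | 0.25 M | 1.50 equiv | 3.00 equiv | 0.39 mol% | 0.92 mM | 25 °C |  | 8.0 h |
| beta | 0.40 M | 0.500 equiv | 3.00 equiv | 0.39 mol% | 0.92 mM | 5 °C |  | 8.0 h |
| gamma | 0.40 M | 0.500 equiv | 3.00 equiv | 1.2 mol% | 2.0 mM | 5 °C |  | 8.0 h |

| run | time / h | target / % |
|---|---|---|
| Tuesday's | 2.00 | 0.7 |
| Tuesday's | 4.00 | 1.4 |
| Tuesday's | 6.00 | 1.4 |
| Tuesday's | 8.00 | 1.7 |
| Tuesday's | 10.0 | 2.4 |
| Tuesday's | 12.0 | 2.0 |
| Monday's | 0.417 | 2.5 |
| Monday's | 0.667 | 4.6 |
| Monday's | 1.33 | 7.7 |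
| Monday's | 2.00 | 11.1 |
| Monday's | 3.00 | 14.9 |
| Monday's | 6.00 | 27.8 |
| Sunday's | 0.833 | 3.8 |
| Sunday's | 2.00 | 8.5 |
| Sunday's | 3.00 | 12.2 |
| Sunday's | 6.00 | 22.5 |
| Sunday's | 12.0 | 39.0 |

(readings scatter by 0.3 percentage points)

1. all flasks from highest to lowest amount of target, in percent of the starting material charged, at 8.0 h (alpha / zeta / delta / beta / gamma)
2. the amount of target, in percent of the starting material charged of the flask you put first, at 8.0 h
3. the amount of target, in percent of the starting material charged of the flask you put last, at 8.0 h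

- no earlier run changes the charge of impurity; that part of a forecast is a guess

Suppose each impurity molecule takes one free catalyst to spent catalyst and does nothing else. Catalyst loss divided by impurity loss is then one at every moment, so time drops out and, with the impurity the smaller charge, the final loss stands in the charges. Alpha carries 8.33%: this is ρ, the impurity charged over the catalyst charged.

Tuesday's run supports this. Its ρ is 107%, and its target lies at 2.0% after 12.0 h. Sunday's ρ is 25.3%, and its target still climbs to 39.0%.

A first estimate takes the rate in percent per hour as proportional to the surviving catalyst, charge minus impurity. But the reagent is charged in equivalents, so its concentration follows the starting material, and the better form divides by the starting concentration as well. This gives κ, the rate over surviving catalyst and starting concentration. The two-hour readings give 39.1 /M²/h on Sunday and 57.3 /M²/h on Monday.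

Monday differs from Sunday in temperature, concentration and loading together, so the objection is that this form is assumed. Tuesday tests it. With its catalyst whole, the scaled form gives 1.47% of target at 2.00 h and the unscaled form 2.68%. The reading is 0.7%, below both and nearer the scaled form.

Carrying ln κ linearly in temperature gives 65.9 /M²/h at 25 °C and 32.8 /M²/h at 5 °C. Over 8.0 h my reckoning then gives:

- alpha 29.0%
- gamma 29.4%
- zeta 13.5%
- beta 6.72%

This reckoning leaves alpha and gamma level, and I put alpha first, at about 29.0%.

Delta's ρ is 94.4%, and its surviving catalyst gives 0.725%. That estimate looks too low: Tuesday's reading at 12.0 h stands at 5.13 target per catalyst charged, more than one, so catalyst turns over before its capture is complete. I place delta near Tuesday's 2.0%, last, below my figure for beta.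

The forecast, from the same runs, reads alpha > zeta > gamma > delta > beta, with 48.5% on top, above my top, and 5.8% last, and starts from “the impurity removes about one catalyst per impurity molecule”.

The flasks give alpha > gamma > zeta > beta > delta, with 31.3% on top and 1.90% last.

    free catalyst + impurity → spent catalyst (k = 6700 /M/h, Ea = 53.0 kJ/mol)
    reagent + catalyst intermediate A → free catalyst + target (k = 47.0 /M/h, Ea = 71.0 kJ/mol)
    second substrate + free catalyst ⇌ catalyst intermediate B (K = 260 /M, k = 760 /M/h, Ea = 46.0 kJ/mol, ΔH = −24.0 kJ/mol)
    reagent + catalyst intermediate B → free catalyst + second product (k = 1100 /M/h, Ea = 56.0 kJ/mol)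
    starting material + free catalyst ⇌ catalyst intermediate A (K = 0.920 /M, k = 590 /M/h, Ea = 41.0 kJ/mol, ΔH = −62.0 kJ/mol)
    (constants at 25 °C)

Alpha has not come to rest at 8.00 h. Its spent catalyst stands at 8.33% against ρ of 8.33% and is still 8.33% at 80.0 h, while its target rises from 31.3% to 95.6%. Ten times the time moves alpha's target peak and leaves its spent catalyst unchanged. Zeta, with ρ of 59.0%, holds 59.0% spent at both times and goes from 15.0% to 76.2%. Delta, with ρ of 94.4% and 93.5% spent at 8.00 h, creeps from 1.90% to 7.26% at 80.0 h.

The readings were generated by integration on assumed constants, and the scatter is random.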